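The route rests on cutting the bond between the benzylic CH2 carbon, alpha to the ketone on ring C (the catechol ring), and the carbon of ring D (the meta-phenylene) that lies meta to the diaryl ether oxygen. Because this CH2 is the only enolisable position of a ring C methyl ketone, a palladium-catalysed enolate arylation with a ring D bromide forms the C-C bond and closes the 18-membered ring in one operation. The precursor is the open chain D-O-B-CH2CH2-A-O-C with a ring C acetyl group, a ring D bromine and three methyl ethers, built by fluoride displacement, Wittig olefination, diimide reduction and iodide-selective Ullmann coupling; BBr3 finally frees the phenols.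

Key step: step 8

Ring labels: ring A = the para-phenylene ring; ring B = the phenol ring that carries the ethylene bridge; ring C = the catechol ring that carries the ketone; ring D = the meta-phenylene ring that carries the CH2 next to the ketone.

Design remark: ring D carries bromine and ring C enters as an iodide, so that the copper step can tell the two halogens apart while the palladium step still finds a reactive C-Br bond; the three phenols stay methyl ethers until the last step.

Assumption: the alkene from step 3 is carried on as its E/Z mixture, because step 4 removes the double bond; the target and all main-route intermediates are free of stereocentres.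

Step 1
Reactants: 1 2-fluoro-3-methoxybenzaldehyde; 2 3-bromophenol
Product: 3 2-(3-bromophenoxy)-3-methoxybenzaldehyde
Conditions: K2CO3, DMF, 120 °C
Reagents that add atoms: none
Why: Nucleophilic aromatic substitution (SNAr): the ortho-formyl group stabilises the Meisenheimer adduct so that the phenoxide of 2 displaces fluoride, while the C-Br bond of 2 is inert in the absence of a metal catalyst.

Step 2
Reactants: 4 4-hydroxybenzyl alcohol
Product: 5 (4-hydroxybenzyl)triphenylphosphonium bromide
Conditions: PPh3·HBr, MeCN, reflux
Reagents that add atoms: triphenylphosphine hydrobromide, SMILES [Br-].c1ccc(cc1)[PH+](c1ccccc1)c1ccccc1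
Why: Phosphonium salt formation by SN1-type substitution: HBr ionises the para-hydroxybenzylic alcohol to a resonance-stabilised cation that triphenylphosphine captures, and the salt should crystallise from the hot solvent.

Step 3
Reactants: 5 (4-hydroxybenzyl)triphenylphosphonium bromide; 3 2-(3-bromophenoxy)-3-methoxybenzaldehyde
Product: 7 4-{2-[2-(3-bromophenoxy)-3-methoxyphenyl]ethenyl}phenol (E/Z mixture), via phenoxide ylide 6 (not isolated)
Conditions: 5 (1.2 equiv), KOtBu (2.4 equiv), THF, 0 °C; then 3, 0 °C to rt; aq. HCl work-up
Reagents that add atoms: none
Why: Wittig olefination: the first equivalent of base forms the phenoxide and the second the ylide, which adds to the non-enolisable aldehyde and collapses to the stilbene and triphenylphosphine oxide.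

Step 4
Reactants: 7 4-{2-[2-(3-bromophenoxy)-3-methoxyphenyl]ethenyl}phenol (E/Z mixture)
Product: 8 4-{2-[2-(3-bromophenoxy)-3-methoxyphenyl]ethyl}phenol
Conditions: TsNHNH2 (excess, in portions), NaOAc, DME/H2O, reflux
Reagents that add atoms: none
Why: Diimide reduction: HN=NH released from the sulfonyl hydrazide transfers two hydrogens to the stilbene double bond in a concerted syn fashion and, unlike hydrogenation over palladium, leaves the aryl C-Br bond intact.

Step 5
Reactants: 9 acetovanillone
Product: 10 1-(4-hydroxy-3-iodo-5-methoxyphenyl)ethanone (5-iodoacetovanillone)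
Conditions: NIS, TFA (cat.), MeCN, rt
Reagents that add atoms: N-iodosuccinimide, SMILES O=C1CCC(=O)N1I
Why: Electrophilic aromatic iodination: the phenol directs iodine to its only free ortho position (C5, the para position being blocked by the acetyl group), and this ring substitution should be much faster than alpha-iodination of the ketone.

Step 6
Reactants: 10 1-(4-hydroxy-3-iodo-5-methoxyphenyl)ethanone
Product: 11 1-(3-iodo-4,5-dimethoxyphenyl)ethanone
Conditions: MeI, K2CO3, acetone, reflux
Reagents that add atoms: iodomethane, SMILES CI
Why: Williamson ether synthesis: the acidic para-acyl phenoxide is O-methylated by SN2 attack on iodomethane, while carbonate is too weak to enolise the ketone for C-methylation.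

Step 7
Reactants: 8 4-{2-[2-(3-bromophenoxy)-3-methoxyphenyl]ethyl}phenol; 11 1-(3-iodo-4,5-dimethoxyphenyl)ethanone
Product: 12 1-[3-(4-{2-[2-(3-bromophenoxy)-3-methoxyphenyl]ethyl}phenoxy)-4,5-dimethoxyphenyl]ethanone (open-chain bromo methyl ketone)
Conditions: 11 (1.5 equiv), CuI (5 mol%), N,N-dimethylglycine hydrochloride (15 mol%), Cs2CO3, 1,4-dioxane, 90 °C
Reagents that add atoms: none
Why: Ullmann diaryl ether coupling (copper-catalysed, amino-acid-promoted): the electron-rich phenoxide of 8 couples at the C-I bond of 11, which reacts with copper far faster than the unactivated ring D C-Br bond, and the excess of 11 with a low copper loading should keep self-coupling of 8 minor.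

Step 8
Reactants: 12 1-[3-(4-{2-[2-(3-bromophenoxy)-3-methoxyphenyl]ethyl}phenoxy)-4,5-dimethoxyphenyl]ethanone
Product: 13 tri-O-methyl marchantin G (18-membered macrocyclic ketone in which the CH2 next to the ring C carbonyl is bonded to ring D, meta to the ring D ether oxygen)
Conditions: Pd(OAc)2 (20 mol%), XPhos (40 mol%), K3PO4 (3 equiv), toluene, 100 °C; 12 added by syringe pump over 12 h (final 2 mM)
Reagents that add atoms: none
Why: Zerovalent palladium, formed in the flask from Pd(OAc)2 and XPhos, inserts into the ring D C-Br bond; K3PO4 generates the enolate of the ring C methyl ketone, which replaces bromide on the arylpalladium bromide (divalent palladium), and C-C reductive elimination makes the CH2-ring D bond and returns zerovalent palladium. The closest known reaction type is the palladium-catalysed alpha-arylation of aryl methyl ketones with aryl bromides, well established between two molecules and, within one molecule, for small and medium rings. The one new ring, the 18-membered macrocycle, closes end to end by reductive elimination from a 19-membered palladacycle that holds the enolate carbon and the ring D carbon on the same metal. No stereocentre is created. Ring closure must beat chain growth and single arylation must beat a second one: syringe-pump addition keeps 12 near millimolar concentration, the substrate offers one enolisable CH3 and an unhindered bromide remote from both ortho-substituted ether junctions, and the bulky ligand together with the secondary, ring-embedded enolate of 13 should disfavour further arylation.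

Step 9
Reactants: 13 tri-O-methyl marchantin G
Product: 14 marchantin G
Conditions: BBr3 (9 equiv), CH2Cl2, -78 °C to rt; then H2O
Reagents that add atoms: none
Why: Lewis acid ether cleavage: BBr3 binds each methoxy oxygen and bromide removes the methyl group by SN2 attack, whereas the diaryl ether bonds offer no alkyl carbon and the ketone is only complexed, so that aqueous work-up should release the three phenols.

Compound list
1 | 2-fluoro-3-methoxybenzaldehyde | O=Cc1cccc(OC)c1F | starting material
2 | 3-bromophenol | Oc1cccc(Br)c1 | starting material
3 | 2-(3-bromophenoxy)-3-methoxybenzaldehyde | O=Cc1cccc(OC)c1Oc1cccc(Br)c1 | intermediate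
4 | 4-hydroxybenzyl alcohol | OCc1ccc(O)cc1 | starting material
5 | (4-hydroxybenzyl)triphenylphosphonium bromide | [Br-].Oc1ccc(cc1)C[P+](c1ccccc1)(c1ccccc1)c1ccccc1 | intermediate
6 | potassium 4-[(triphenylphosphoranylidene)methyl]phenolate (phenoxide ylide, not isolated) | [K+].[O-]c1ccc(cc1)C=P(c1ccccc1)(c1ccccc1)c1ccccc1 | intermediate
7 | 4-{2-[2-(3-bromophenoxy)-3-methoxyphenyl]ethenyl}phenol (E/Z mixture) | Oc1ccc(cc1)C=Cc1cccc(OC)c1Oc1cccc(Br)c1 | intermediate
8 | 4-{2-[2-(3-bromophenoxy)-3-methoxyphenyl]ethyl}phenol | Oc1ccc(cc1)CCc1cccc(OC)c1Oc1cccc(Br)c1 | intermediate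
9 | acetovanillone, 1-(4-hydroxy-3-methoxyphenyl)ethanone | CC(=O)c1ccc(O)c(OC)c1 | starting material
10 | 1-(4-hydroxy-3-iodo-5-methoxyphenyl)ethanone | CC(=O)c1cc(I)c(O)c(OC)c1 | intermediate
11 | 1-(3-iodo-4,5-dimethoxyphenyl)ethanone | CC(=O)c1cc(I)c(OC)c(OC)c1 | intermediate
12 | 1-[3-(4-{2-[2-(3-bromophenoxy)-3-methoxyphenyl]ethyl}phenoxy)-4,5-dimethoxyphenyl]ethanone | CC(=O)c1cc(OC)c(OC)c(c1)Oc1ccc(cc1)CCc1cccc(OC)c1Oc1cccc(Br)c1 | intermediate
13 | tri-O-methyl marchantin G | O=C1Cc2cccc(c2)Oc2c(OC)cccc2CCc2ccc(cc2)Oc2cc1cc(OC)c2OC | intermediate
14 | marchantin G | O=C1Cc2cccc(c2)Oc2c(O)cccc2CCc2ccc(cc2)Oc2cc1cc(O)c2O | target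

Total step count: 9

Longest linear sequence: 6 steps (steps 1, 3, 4, 7, 8, 9 from compound 1; the branch from compound 4 through steps 2, 3, 4, 7, 8, 9 is equally long).

Steps most likely to fail

1. Step 8. Intermolecular enolate arylation may outrun ring closure and lead to chain growth. The arylpalladium intermediate may be reduced with loss of bromine. The newly formed benzylic CH2 may be arylated a second time. The fallback replaces the weakly acidic methyl ketone by a fully formed, stabilised carbon nucleophile, replaces palladium by copper, and removes the activating group afterwards. It sets out from 12 and returns to the route at 13. Claisen-type C-acylation of the methyl ketone with dimethyl carbonate (NaH, THF, reflux) should give methyl 3-[3-(4-{2-[2-(3-bromophenoxy)-3-methoxyphenyl]ethyl}phenoxy)-4,5-dimethoxyphenyl]-3-oxopropanoate F1. Intramolecular copper-catalysed arylation of this 1,3-dicarbonyl compound at the ring D bromide (CuI, L-proline, Cs2CO3, DMSO, 70 °C, slow addition) should give the macrocyclic alpha-aryl beta-keto ester F2, racemic at the new CH. Krapcho demethoxycarbonylation (LiCl, wet DMSO, 140 °C) would erase that stereocentre and deliver 13.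

2. Step 7. Copper may also insert into the ring D C-Br bond of 8 or of 12, so that the bromophenol couples with itself and chains form. Carbonate at 90 °C may also start self-condensation of the methyl ketone. The fallback is an oxidative coupling at room temperature that does not activate carbon-halogen bonds. It sets out from 11 and returns at 12. Miyaura borylation of 11 (PdCl2(dppf), bis(pinacolato)diboron, KOAc, dioxane, 80 °C) should give 1-[3,4-dimethoxy-5-(4,4,5,5-tetramethyl-1,3,2-dioxaborolan-2-yl)phenyl]ethanone F3. Oxidative removal of pinacol (NaIO4, NH4OAc, acetone/H2O) should give (5-acetyl-2,3-dimethoxyphenyl)boronic acid F4. Chan-Lam coupling of F4 with phenol 8 (Cu(OAc)2, pyridine, 4 Å molecular sieves, CH2Cl2, air, rt) should give 12 with the ring D bromine untouched.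

3. Step 3. After the first deprotonation the phosphonium phenoxide may expel triphenylphosphine (1,6-elimination to a para-quinone methide that polymerises) before the second deprotonation forms the ylide. The sparingly soluble salt may also react incompletely. The fallback masks the phenol as a benzyl ether and unmasks it after the reduction. It sets out from 3 and returns at 8. Commercial 4-(benzyloxy)benzyl chloride and PPh3 (toluene, reflux) should give [4-(benzyloxy)benzyl]triphenylphosphonium chloride F5. KOtBu (THF, 0 °C) should convert it into the benzyloxybenzylidene ylide F6, which is not isolated and reacts with 3 to give 1-(benzyloxy)-4-{2-[2-(3-bromophenoxy)-3-methoxyphenyl]ethenyl}benzene F7 as an E/Z mixture. Diimide reduction under the conditions of step 4 should give 1-(benzyloxy)-4-{2-[2-(3-bromophenoxy)-3-methoxyphenyl]ethyl}benzene F8. BCl3 with pentamethylbenzene (CH2Cl2, -78 °C) should remove the benzyl group without touching the methyl ether or the bromide and deliver 8.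

Further compounds
F1 | step 8 | methyl 3-[3-(4-{2-[2-(3-bromophenoxy)-3-methoxyphenyl]ethyl}phenoxy)-4,5-dimethoxyphenyl]-3-oxopropanoate | COC(=O)CC(=O)c1cc(OC)c(OC)c(c1)Oc1ccc(cc1)CCc1cccc(OC)c1Oc1cccc(Br)c1
F2 | step 8 | tri-O-methyl marchantin G bearing a methoxycarbonyl group on the carbon between the ketone and ring D (racemic) | COC(=O)C1C(=O)c2cc(OC)c(OC)c(c2)Oc2ccc(cc2)CCc2cccc(OC)c2Oc2cccc1c2
F3 | step 7 | 1-[3,4-dimethoxy-5-(4,4,5,5-tetramethyl-1,3,2-dioxaborolan-2-yl)phenyl]ethanone | CC(=O)c1cc(OC)c(OC)c(c1)B1OC(C)(C)C(C)(C)O1
F4 | step 7 | (5-acetyl-2,3-dimethoxyphenyl)boronic acid | CC(=O)c1cc(OC)c(OC)c(c1)B(O)O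
F5 | step 3 | [4-(benzyloxy)benzyl]triphenylphosphonium chloride | [Cl-].C(c1ccc(OCc2ccccc2)cc1)[P+](c1ccccc1)(c1ccccc1)c1ccccc1
F6 | step 3 | [4-(benzyloxy)benzylidene]triphenylphosphorane (not isolated) | C(=P(c1ccccc1)(c1ccccc1)c1ccccc1)c1ccc(OCc2ccccc2)cc1
F7 | step 3 | 1-(benzyloxy)-4-{2-[2-(3-bromophenoxy)-3-methoxyphenyl]ethenyl}benzene (E/Z mixture) | COc1cccc(C=Cc2ccc(OCc3ccccc3)cc2)c1Oc1cccc(Br)c1
F8 | step 3 | 1-(benzyloxy)-4-{2-[2-(3-bromophenoxy)-3-methoxyphenyl]ethyl}benzene | COc1cccc(CCc2ccc(OCc3ccccc3)cc2)c1Oc1cccc(Br)c1
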